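Its constants were set for the occasion, and the outcome is calculated.

Per mole of substrate opened, how much target forms, and how much of it stays dissolved?

| flask | substrate | first nucleophile | second nucleophile | time |
|---|---|---|---|---|
| gamma | 0.15 M | 1.30 equiv | 1.50 equiv | 12 h |
| epsilon | 0.30 M | 1.30 equiv | 1.50 equiv | 12 h |
| delta | 0.60 M | 1.30 equiv | 1.50 equiv | 12 h |

* [target] (only what is free in solution) at the end for gamma, epsilon, delta, in this order
* how the row runs (rises, then falls / falls, then rises / hardly changes / rises all the way / falls all the way)

    substrate → intermediate (k1 = 0.00139 min⁻¹)
    first nucleophile + intermediate → target (k2 = 9.76 L mol⁻¹ min⁻¹)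
    second nucleophile + intermediate → other capture product (k3 = 16.6 L mol⁻¹ min⁻¹)
    intermediate → solvolysis product (k4 = 1.87 min⁻¹)
    crystals ⇌ target, rate k5*(cs5 - [target]) while solid is left; crystals form when [target] > cs5 (cs5 = 0.11 M, k5 = 0.0377 min⁻¹)
    intermediate → decomposed reagent (k6 = 0.0356 min⁻¹)
    second nucleophile → decomposition product (k7 = 1.02 × 10⁻⁵ min⁻¹)

How much substrate opens? Opening is first order at 0.00139 min⁻¹, so in 12 h the converted part is 63.2%, the same in each flask. Solvolysis consumes intermediate at 1.87 min⁻¹, far faster than substrate opens. So we treat intermediate as consumed as it forms.

Who captures it? Let φ be the capture share: the rate of capture by first nucleophile over the sum of the four rates consuming intermediate. At the charged concentrations, φ is 25.2% in gamma, 28.9% in epsilon and 31.1% in delta.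

But both nucleophiles fall during the run, and at charged ratios 1.96 mol of second nucleophile goes per mole of target. So we replace each falling curve by its mean, charge minus half the estimated use. This gives 25.4%, 29.4% and 32.0%. We carry this mean capture share, the fraction of opened substrate becoming target with both nucleophiles at their mean concentrations. In delta the mean moves φ by 0.90 percentage points.

Does target pass its solubility, 0.11 M? Conversion times share times charge gives 0.0241 M in gamma and 0.0558 M in epsilon, both below it, so both stay dissolved. Delta gives 0.122 M, above it. On this reckoning delta crosses at 10.2 h, which leaves more time than the crystal response time 0.442 h. So we put free target in delta above solubility by its formation rate over the dissolution coefficient, 0.00261 M, which gives 0.113 M. Our row rises from flask to flask.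

The forecast gives 0.024 M, 0.056 M and 0.1127 M, and says the row rises all the way, with “crystallisation holds its free target just above that limit”.

The simulation gives 0.0241 M, 0.0558 M and 0.113 M; the row rises all the way.

In gamma at 4.56 h, substrate has a half-life of 8.3 h by opening, far longer than the 0.37 min of intermediate by solvolysis, and intermediate is made and used at a ratio of 1.00. Delta at 12.0 h holds target at 20.3% of the substrate charged, crystals counted, where conversion times the carried share gives 20.2%; gamma at 120 h, with substrate at 0%, holds 25.5%, where the same mean share, taken over full conversion, gives 25.5%.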